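**Plan**
- Carotenoid numbering is used: ring C1–C6, chain from C7, primed numbers for the acyclic half. The retrosynthesis cuts the ring-to-chain bond C6–C7 first (it is formed last), then C7'=C8' (Wittig) and C7=C8 (one-carbon iodo-olefination of a C8 aldehyde), which exposes symmetrical crocetindialdehyde (C8–C8'). The acyclic terminus is disconnected at C3'=C4' (Horner–Wadsworth–Emmons). The ring side chain is cut at its trisubstituted olefin (cross-metathesis) and at the C2–allyl bond (oxy-Cope).
- Forward, ring half: 2-methylcyclohexenone → allyl carbinol → 3-allyl-2,2-dimethyl ketone → 2,2,6-trimethyl ketone carrying the silylated hydroxyprenyl chain → tosylhydrazone.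
- Forward, chain half and union: (R)-lavandulol → C15 phosphonium salt; crocetindialdehyde → C21 iodo-aldehyde → C36 polyenyl iodide; hydrazone + iodide → C50 skeleton; desilylation.
- Enabling feature: in the six-membered β-end ring, C6 is a former ketone carbon flanked by the quaternary C1 (gem-dimethyl, no hydrogen) and by C5 (one hydrogen, one methyl). A palladium carbene at C6 therefore takes the polyenyl group at C7 and can eliminate hydride only toward C5, so the C6–C7 bond and the C5=C6 ring olefin arise together from the ketone.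
- Stereochemistry: C2 (R) comes from a Ti(OiPr)4/(R)-BINOL-catalysed allylation whose carbinol centre is relayed to C2 by a suprafacial [3,3] shift. C2' (S) comes from (R)-lavandulol. The E-olefins come from cross-metathesis, Horner–Wadsworth–Emmons, Takai and Wittig/iodine equilibration.

Key step: step 16

Remark: (R)-lavandulol and crocetindialdehyde are taken as purchasable, and (R)-BINOL is taken to give the (R)-carbinol in step 1 (the antipodal ligand would be used if the sense of induction were opposite).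

**Route**

Step 1
Reactants: 1 2-methylcyclohex-2-en-1-one
Product: 2 (1R)-2-methyl-1-(prop-2-en-1-yl)cyclohex-2-en-1-ol
Conditions: Ti(OiPr)4 (20 mol%), (R)-BINOL (20 mol%), iPrOH (20 equiv), Sn(CH2CH=CH2)4 (1.5 equiv), CH2Cl2, rt
Reagents that add atoms: tetraallylstannane C=CC[Sn](CC=C)(CC=C)CC=C
Why: Ti(OiPr)4/(R)-BINOL-catalysed asymmetric 1,2-allylation of a ketone: the chiral Lewis acid formed from Ti(OiPr)4 and (R)-BINOL binds the enone carbonyl and the allylstannane attacks one face at the carbonyl carbon only, which should set the tertiary carbinol centre as R under ligand control.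

Step 2
Reactants: 2 (1R)-2-methyl-1-(prop-2-en-1-yl)cyclohex-2-en-1-ol
Product: 5 (3R)-2,2-dimethyl-3-(prop-2-en-1-yl)cyclohexan-1-one, via potassium alkoxide 3 (not isolated), via potassium enolate 4 (not isolated)
Conditions: KH, 18-crown-6, THF, 0 °C to rt; then MeI, −78 to 0 °C
Reagents that add atoms: iodomethane CI
Why: Anionic oxy-Cope rearrangement followed by enolate alkylation: the alkoxide of the 3-oxido-1,5-diene shifts the allyl group suprafacially [3,3] from C1 to C3 on the same ring face, so the carbinol configuration is relayed to C3 (R), and the regiodefined tetrasubstituted enolate is C-methylated to create the gem-dimethyl carbon.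

Step 3
Reactants: 5 (3R)-2,2-dimethyl-3-(prop-2-en-1-yl)cyclohexan-1-one
Product: 7 (3R,6RS)-2,2,6-trimethyl-3-(prop-2-en-1-yl)cyclohexan-1-one, via lithium enolate 6 (not isolated)
Conditions: LiN(iPr)2, THF, −78 °C; then MeI, −78 to −20 °C
Reagents that add atoms: iodomethane CI
Why: Kinetic enolate alkylation: only C6 carries α-hydrogens, so a single enolate forms and is methylated; the new centre arises as an epimer mixture, which is harmless because this carbon becomes sp2 in step 16.

Step 4
Reactants: 7 (3R,6RS)-2,2,6-trimethyl-3-(prop-2-en-1-yl)cyclohexan-1-one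
Product: 8 (2E)-2-methyl-4-[(1R,4RS)-2,2,4-trimethyl-3-oxocyclohexyl]but-2-enal
Conditions: methacrolein (5 equiv), second-generation Hoveyda–Grubbs catalyst (H2IMes)Cl2Ru=CH(2-iPrO-C6H4) (5 mol%), CH2Cl2, 40 °C
Reagents that add atoms: methacrolein CC(=C)C=O
Why: Olefin cross-metathesis of a terminal alkene with an electron-poor 1,1-disubstituted partner: ethene is lost and the trisubstituted enal should form as the thermodynamically preferred E isomer, which fixes the side-chain olefin geometry.

Step 5
Reactants: 8 (2E)-2-methyl-4-[(1R,4RS)-2,2,4-trimethyl-3-oxocyclohexyl]but-2-enal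
Product: 9 (3R,6RS)-3-[(2E)-4-hydroxy-3-methylbut-2-en-1-yl]-2,2,6-trimethylcyclohexan-1-one
Conditions: NaBH4 (0.5 equiv), MeOH/CH2Cl2, −78 to −40 °C
Reagents that add atoms: none
Why: Chemoselective 1,2-reduction: the unhindered aldehyde takes hydride at low temperature, while the ketone, flanked by a quaternary and a tertiary carbon, should be left.

Step 6
Reactants: 9 (3R,6RS)-3-[(2E)-4-hydroxy-3-methylbut-2-en-1-yl]-2,2,6-trimethylcyclohexan-1-one
Product: 10 (3R,6RS)-3-[(2E)-4-{[tert-butyl(diphenyl)silyl]oxy}-3-methylbut-2-en-1-yl]-2,2,6-trimethylcyclohexan-1-one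
Conditions: tBuPh2SiCl, imidazole, DMF, rt
Reagents that add atoms: tert-butyl(chloro)diphenylsilane CC(C)(C)[Si](Cl)(c1ccccc1)c1ccccc1
Why: Silyl ether formation at the primary allylic alcohol gives a group that should withstand the acidic condensation of step 7 and the hot alkoxide of step 16, and it prevents palladium-mediated oxidation of the alcohol.

Step 7
Reactants: 10 (3R,6RS)-3-[(2E)-4-{[tert-butyl(diphenyl)silyl]oxy}-3-methylbut-2-en-1-yl]-2,2,6-trimethylcyclohexan-1-one
Product: 11 N-tosylhydrazone of ketone 10 [N'-{(3R,6RS)-3-[(2E)-4-{[tert-butyl(diphenyl)silyl]oxy}-3-methylbut-2-en-1-yl]-2,2,6-trimethylcyclohexylidene}-4-methylbenzenesulfonohydrazide]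
Conditions: TsNHNH2 (1.5 equiv), pyridinium p-toluenesulfonate (cat.), EtOH, 70 °C
Reagents that add atoms: 4-methylbenzenesulfonohydrazide Cc1ccc(cc1)S(=O)(=O)NN
Why: Acid-catalysed condensation of a ketone with a sulfonyl hydrazide; the hindered carbonyl should react slowly but cleanly because the molecule has no other electrophilic site.

Step 8
Reactants: 12 (R)-lavandulol [(2R)-5-methyl-2-(prop-1-en-2-yl)hex-4-en-1-ol]
Product: 13 (2S)-2-(2-hydroxypropan-2-yl)-5-methylhex-4-en-1-ol
Conditions: Co(acac)2 (20 mol%), PhSiH3, O2 (1 atm), THF/iPrOH, rt; aqueous Na2S2O3 work-up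
Reagents that add atoms: dioxygen O=O
Why: Mukaiyama hydration (hydrogen-atom transfer from the cobalt hydride generated from Co(acac)2 and PhSiH3, then O2 capture): the hydrogen atom should go to the exposed terminal CH2 of the 1,1-disubstituted isopropenyl group in preference to the trisubstituted prenyl olefin, giving the Markovnikov tertiary alcohol; the chiral-pool stereocentre is not touched (its descriptor becomes S only through the priority change).

Step 9
Reactants: 13 (2S)-2-(2-hydroxypropan-2-yl)-5-methylhex-4-en-1-ol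
Product: 14 bis(triethylsilyl) ether of diol 13
Conditions: Et3SiOTf (2.5 equiv), 2,6-lutidine, CH2Cl2, −78 to 0 °C
Reagents that add atoms: triethylsilyl trifluoromethanesulfonate CC[Si](CC)(CC)OS(=O)(=O)C(F)(F)F
Why: Exhaustive silylation with a silyl triflate caps the primary alcohol and also the hindered tertiary alcohol, which would otherwise allow retro-aldol cleavage of the aldehyde made in step 10.

Step 10
Reactants: 14 bis(triethylsilyl) ether of diol 13
Product: 15 (2R)-5-methyl-2-{2-[(triethylsilyl)oxy]propan-2-yl}hex-4-enal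
Conditions: (COCl)2, DMSO, CH2Cl2, −78 to −30 °C; then Et3N, −78 to 0 °C
Reagents that add atoms: none
Why: Swern oxidation with in-situ cleavage of the primary triethylsilyl ether: the chlorosulfonium reagent removes and oxidises only the unhindered primary silyl ether, the tertiary one stays, and the cold basic quench should keep the α-stereocentre intact.

Step 11
Reactants: 15 (2R)-5-methyl-2-{2-[(triethylsilyl)oxy]propan-2-yl}hex-4-enal; 16 ethyl (2E)-4-(diethoxyphosphoryl)-3-methylbut-2-enoate
Product: 18 ethyl (2E,4E,6S)-3,7-dimethyl-6-(3-methylbut-2-en-1-yl)-7-[(triethylsilyl)oxy]octa-2,4-dienoate, via lithiated phosphonate 17 (not isolated)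
Conditions: 16, LiN(SiMe3)2, THF, −78 °C; then 15, −78 to 0 °C
Reagents that add atoms: none
Why: Horner–Wadsworth–Emmons olefination with a vinylogous stabilised phosphonate anion: reversible addition and syn-elimination should give the E olefin at C3'=C4' within a (2E,4E)-dienoate, and the weakly basic anion spares the α-stereocentre.

Step 12
Reactants: 18 ethyl (2E,4E,6S)-3,7-dimethyl-6-(3-methylbut-2-en-1-yl)-7-[(triethylsilyl)oxy]octa-2,4-dienoate
Product: 19 (2E,4E,6S)-3,7-dimethyl-6-(3-methylbut-2-en-1-yl)-7-[(triethylsilyl)oxy]octa-2,4-dien-1-ol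
Conditions: iBu2AlH (2.5 equiv), CH2Cl2, −78 °C; aqueous potassium sodium tartrate work-up
Reagents that add atoms: none
Why: 1,2-Reduction of a conjugated ester by an aluminium hydride should give the allylic alcohol without touching the olefins or the silyl ether.

Step 13
Reactants: 19 (2E,4E,6S)-3,7-dimethyl-6-(3-methylbut-2-en-1-yl)-7-[(triethylsilyl)oxy]octa-2,4-dien-1-ol
Product: 21 [(2E,4E,6S)-3,7-dimethyl-6-(3-methylbut-2-en-1-yl)-7-[(triethylsilyl)oxy]octa-2,4-dien-1-yl](triphenyl)phosphonium bromide, via allylic bromide 20 (not isolated)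
Conditions: CBr4, PPh3, CH2Cl2, −20 °C; then further PPh3, rt; precipitation with Et2O
Reagents that add atoms: tetrabromomethane BrC(Br)(Br)Br; triphenylphosphine c1ccc(cc1)P(c1ccccc1)c1ccccc1
Why: Appel bromination (neutral SN2 at the primary allylic carbon, so the acid-labile tertiary silyl ether and the diene are kept) followed by quaternisation of PPh3 should give the Wittig salt.

Step 14
Reactants: 22 crocetindialdehyde [(2E,4E,6E,8E,10E,12E,14E)-2,6,11,15-tetramethylhexadeca-2,4,6,8,10,12,14-heptaenedial]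
Product: 23 (2E,4E,6E,8E,10E,12E,14E,16E)-17-iodo-2,6,11,15-tetramethylheptadeca-2,4,6,8,10,12,14,16-octaenal
Conditions: CHI3 (1 equiv), CrCl2 (6 equiv), 22 (3 equiv), THF/1,4-dioxane, 0 °C to rt, dark
Reagents that add atoms: iodoform IC(I)I
Why: Takai olefination: the geminal dichromium species from CHI3 and CrCl2 adds to one aldehyde and eliminates to the E-vinyl iodide (this carbon becomes C7), and the excess of the symmetrical dialdehyde should hold the reaction at mono-olefination.

Step 15
Reactants: 21 C15 phosphonium bromide; 23 C21 iodo-octaenal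
Product: 25 all-E C36 polyenyl iodide (iodine at C7; triethylsilyl ether at the C1' oxygen; full name in the compound list), via phosphorus ylide 24 (not isolated)
Conditions: 21, NaN(SiMe3)2, THF, −78 °C; then 23, −78 to 0 °C; crude product I2 (cat.), CH2Cl2, rt, diffuse light
Reagents that add atoms: none
Why: Wittig olefination of the polyenal with the allylic ylide forms C7'=C8'; the E/Z mixture expected at this bond should converge on the all-E chain under iodine catalysis, because a Z bond next to the methyl-bearing C9' is sterically disfavoured.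

Step 16
Reactants: 11 N-tosylhydrazone of ketone 10; 25 all-E C36 polyenyl iodide
Product: 27 bis-silyl ether of the target (triethylsilyl at the C1' oxygen; tert-butyldiphenylsilyl at the side-chain oxygen), via diazoalkane 26 (not isolated)
Conditions: Pd2(dba)3 (2.5 mol%), XPhos (10 mol%), LiOtBu (2.5 equiv), 1,4-dioxane, 80 °C, argon, dark
Reagents that add atoms: none
Why: LiOtBu deprotonates hydrazone 11, which loses sulfinate to give diazoalkane 26, while zerovalent palladium inserts into the C7–I bond of 25; the polyenylpalladium iodide captures 26 with loss of N2 to give a palladium carbene at ring carbon C6, and migratory insertion of the polyenyl group makes the C6–C7 bond. The resulting allylpalladium species can undergo syn β-hydride elimination only from its C6-bound form and only toward C5, because C1 is quaternary and C8 has no sp3 neighbour, so the tetrasubstituted C5=C6 ring olefin is formed in the same event and base returns the catalyst. The closest known reaction type is the palladium-catalysed coupling of ketone N-tosylhydrazones with alkenyl halides to give 1,3-dienes, a carbene cross-coupling that is known to deliver polysubstituted olefins from α-branched hydrazones. No ring is closed and no stereocentre is formed: the epimeric C5 of 11 becomes sp2 (facial exchange of the allylpalladium unit lets either epimer reach a syn hydrogen), C2 and C2' are remote from the reacting atoms, and the C7=C8 bond should emerge E because the allyl intermediate can relax to the less hindered geometry. The step needs regioselective elimination, secured by the gem-dimethyl C1, and chemoselectivity for the vinyl iodide over the silyl ethers and the polyene, secured by fast oxidative addition, a hydroxyl-free substrate and a bulky biaryl phosphine that favours carbene capture over Bamford–Stevens decomposition.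

Step 17
Reactants: 27 bis-silyl ether of the target
Product: 28 (2R,2'S)-2-[(2E)-4-hydroxy-3-methylbut-2-en-1-yl]-2'-(3-methylbut-2-en-1-yl)-3',4'-didehydro-1',2'-dihydro-β,ψ-caroten-1'-ol (target)
Conditions: Bu4NF (4 equiv), THF, 0 °C to rt; crystallisation of the all-E isomer
Reagents that add atoms: none
Why: Fluoride-induced cleavage of both silyl ethers under non-acidic conditions should release the primary allylic and the tertiary alcohol without harming the polyene or the two stereocentres.

**Compound list**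
1 | 2-methylcyclohex-2-en-1-one | CC1=CCCCC1=O | starting material
2 | (1R)-2-methyl-1-(prop-2-en-1-yl)cyclohex-2-en-1-ol | C=CC[C@]1(O)CCCC=C1C | intermediate
3 | potassium (1R)-2-methyl-1-(prop-2-en-1-yl)cyclohex-2-en-1-olate | C=CC[C@]1([O-])CCCC=C1C.[K+] | intermediate
4 | potassium (3R)-2-methyl-3-(prop-2-en-1-yl)cyclohex-1-en-1-olate | [K+].[O-]C1=C(C)[C@@H](CC=C)CCC1 | intermediate
5 | (3R)-2,2-dimethyl-3-(prop-2-en-1-yl)cyclohexan-1-one | O=C1CCC[C@H](CC=C)C1(C)C | intermediate
6 | lithium (5R)-6,6-dimethyl-5-(prop-2-en-1-yl)cyclohex-1-en-1-olate | [Li+].[O-]C1=CCC[C@H](CC=C)C1(C)C | intermediate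
7 | (3R,6RS)-2,2,6-trimethyl-3-(prop-2-en-1-yl)cyclohexan-1-one | CC1CC[C@H](CC=C)C(C)(C)C1=O | intermediate
8 | (2E)-2-methyl-4-[(1R,4RS)-2,2,4-trimethyl-3-oxocyclohexyl]but-2-enal | CC1CC[C@H](C/C=C(\C)C=O)C(C)(C)C1=O | intermediate
9 | (3R,6RS)-3-[(2E)-4-hydroxy-3-methylbut-2-en-1-yl]-2,2,6-trimethylcyclohexan-1-one | CC1CC[C@H](C/C=C(\C)CO)C(C)(C)C1=O | intermediate
10 | (3R,6RS)-3-[(2E)-4-{[tert-butyl(diphenyl)silyl]oxy}-3-methylbut-2-en-1-yl]-2,2,6-trimethylcyclohexan-1-one | CC1CC[C@H](C/C=C(\C)CO[Si](c2ccccc2)(c2ccccc2)C(C)(C)C)C(C)(C)C1=O | intermediate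
11 | N'-{(3R,6RS)-3-[(2E)-4-{[tert-butyl(diphenyl)silyl]oxy}-3-methylbut-2-en-1-yl]-2,2,6-trimethylcyclohexylidene}-4-methylbenzenesulfonohydrazide | CC1CC[C@H](C/C=C(\C)CO[Si](c2ccccc2)(c2ccccc2)C(C)(C)C)C(C)(C)C1=NNS(=O)(=O)c1ccc(C)cc1 | intermediate
12 | (R)-lavandulol, (2R)-5-methyl-2-(prop-1-en-2-yl)hex-4-en-1-ol | CC(C)=CC[C@@H](CO)C(C)=C | starting material
13 | (2S)-2-(2-hydroxypropan-2-yl)-5-methylhex-4-en-1-ol | CC(C)=CC[C@@H](CO)C(C)(C)O | intermediate
14 | bis(triethylsilyl) ether of 13, (2S)-5-methyl-1-[(triethylsilyl)oxy]-2-{2-[(triethylsilyl)oxy]propan-2-yl}hex-4-ene | CC(C)=CC[C@@H](CO[Si](CC)(CC)CC)C(C)(C)O[Si](CC)(CC)CC | intermediate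
15 | (2R)-5-methyl-2-{2-[(triethylsilyl)oxy]propan-2-yl}hex-4-enal | CC(C)=CC[C@@H](C=O)C(C)(C)O[Si](CC)(CC)CC | intermediate
16 | ethyl (2E)-4-(diethoxyphosphoryl)-3-methylbut-2-enoate (commercial material, predominantly E) | CCOC(=O)/C=C(\C)CP(=O)(OCC)OCC | starting material
17 | lithium 1-(diethoxyphosphoryl)-4-ethoxy-2-methyl-4-oxobut-2-en-1-ide | [Li+].CCOC(=O)/C=C(\C)[CH-]P(=O)(OCC)OCC | intermediate
18 | ethyl (2E,4E,6S)-3,7-dimethyl-6-(3-methylbut-2-en-1-yl)-7-[(triethylsilyl)oxy]octa-2,4-dienoate | CC(C)=CC[C@@H](/C=C/C(C)=C/C(=O)OCC)C(C)(C)O[Si](CC)(CC)CC | intermediate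
19 | (2E,4E,6S)-3,7-dimethyl-6-(3-methylbut-2-en-1-yl)-7-[(triethylsilyl)oxy]octa-2,4-dien-1-ol | CC(C)=CC[C@@H](/C=C/C(C)=C/CO)C(C)(C)O[Si](CC)(CC)CC | intermediate
20 | {[(3S,4E,6E)-8-bromo-2,6-dimethyl-3-(3-methylbut-2-en-1-yl)octa-4,6-dien-2-yl]oxy}(triethyl)silane | CC(C)=CC[C@@H](/C=C/C(C)=C/CBr)C(C)(C)O[Si](CC)(CC)CC | intermediate
21 | [(2E,4E,6S)-3,7-dimethyl-6-(3-methylbut-2-en-1-yl)-7-[(triethylsilyl)oxy]octa-2,4-dien-1-yl](triphenyl)phosphonium bromide | CC(C)=CC[C@@H](/C=C/C(C)=C/C[P+](c1ccccc1)(c1ccccc1)c1ccccc1)C(C)(C)O[Si](CC)(CC)CC.[Br-] | intermediate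
22 | crocetindialdehyde, (2E,4E,6E,8E,10E,12E,14E)-2,6,11,15-tetramethylhexadeca-2,4,6,8,10,12,14-heptaenedial | O=C/C(C)=C/C=C/C(C)=C/C=C/C=C(C)/C=C/C=C(C)/C=O | starting material
23 | (2E,4E,6E,8E,10E,12E,14E,16E)-17-iodo-2,6,11,15-tetramethylheptadeca-2,4,6,8,10,12,14,16-octaenal | O=C/C(C)=C/C=C/C(C)=C/C=C/C=C(C)/C=C/C=C(C)/C=C/I | intermediate
24 | triethyl{[(3S,4E,6E)-2,6-dimethyl-3-(3-methylbut-2-en-1-yl)-8-(triphenyl-λ5-phosphanylidene)octa-4,6-dien-2-yl]oxy}silane | CC(C)=CC[C@@H](/C=C/C(C)=C/C=P(c1ccccc1)(c1ccccc1)c1ccccc1)C(C)(C)O[Si](CC)(CC)CC | intermediate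
25 | triethyl{[(3S,4E,6E,8E,10E,12E,14E,16E,18E,20E,22E,24E)-25-iodo-2,6,10,14,19,23-hexamethyl-3-(3-methylbut-2-en-1-yl)pentacosa-4,6,8,10,12,14,16,18,20,22,24-undecaen-2-yl]oxy}silane | CC(C)=CC[C@@H](/C=C/C(C)=C/C=C/C(C)=C/C=C/C(C)=C/C=C/C=C(C)/C=C/C=C(C)/C=C/I)C(C)(C)O[Si](CC)(CC)CC | intermediate
26 | tert-butyl{[(2E)-4-[(1R,4RS)-3-diazo-2,2,4-trimethylcyclohexyl]-2-methylbut-2-en-1-yl]oxy}diphenylsilane | CC1CC[C@H](C/C=C(\C)CO[Si](c2ccccc2)(c2ccccc2)C(C)(C)C)C(C)(C)C1=[N+]=[N-] | intermediate
27 | bis-silyl ether of 28 (triethylsilyl at the C1' oxygen; tert-butyldiphenylsilyl at the side-chain oxygen) | CC(C)=CC[C@@H](/C=C/C(C)=C/C=C/C(C)=C/C=C/C(C)=C/C=C/C=C(C)/C=C/C=C(C)/C=C/C1=C(C)CC[C@H](C/C=C(\C)CO[Si](c2ccccc2)(c2ccccc2)C(C)(C)C)C1(C)C)C(C)(C)O[Si](CC)(CC)CC | intermediate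
28 | (2R,2'S)-2-[(2E)-4-hydroxy-3-methylbut-2-en-1-yl]-2'-(3-methylbut-2-en-1-yl)-3',4'-didehydro-1',2'-dihydro-β,ψ-caroten-1'-ol | CC(C)=CC[C@@H](/C=C/C(C)=C/C=C/C(C)=C/C=C/C(C)=C/C=C/C=C(C)/C=C/C=C(C)/C=C/C1=C(C)CC[C@H](C/C=C(\C)CO)C1(C)C)C(C)(C)O | target

**Count**
Total steps: 17. Longest linear sequence: 9 steps (12 to 28 through steps 8–13, 15, 16 and 17; the ring branch 1 to 28 through steps 1–7, 16 and 17 is equally long).

**Steps most likely to fail**

1. Step 16. The doubly α-branched diazoalkane may lose nitrogen and undergo a 1,2-hydride shift faster than it is captured by the hindered polyenylpalladium species, and the polyenyl iodide may degrade in hot alkoxide. The fallback sets out from ketone 10 and iodide 25 and comes back at 27. Ketone 10 is deprotonated with KN(SiMe3)2 and trapped with PhNTf2 (THF, −78 °C) to give the enol triflate F1; the regiochemistry is fixed because only one α-carbon carries hydrogen. Iodide 25 is converted with Me3SnSnMe3 and Pd(PPh3)4 (cat.) into the polyenyl trimethylstannane F2. Stille coupling of F1 with F2 (Pd2(dba)3, AsPh3, NMP, 50 °C) should give 27, which enters step 17.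

2. Step 2. The alkoxide may fragment by retro-allylation and recombine, which would erode the chirality transfer, and enolate equilibration may lead to methylation at oxygen or at C6. The fallback sets out from enone 1 and comes back at enal 8. Copper-catalysed asymmetric conjugate addition of but-3-enylmagnesium bromide to 1 (Cu(OTf)2, chiral N-heterocyclic carbene ligand, Et2O, 0 °C), with methylation of the magnesium enolate in the same flask (MeI, DMPU), gives the butenyl ketone F3. LiN(iPr)2 and MeI then give the trimethyl ketone F4. One-position olefin isomerisation (RuHCl(CO)(PPh3)3, toluene, 80 °C) gives the but-2-enyl ketone F5. Cross-metathesis of F5 with methacrolein (second-generation Hoveyda–Grubbs catalyst (H2IMes)Cl2Ru=CH(2-iPrO-C6H4)) releases propene and gives 8.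

3. Step 14. Olefination may run on at the second aldehyde to the bis(iodovinyl) polyene, and reductive coupling of the excess dialdehyde by CrCl2 may compete. The fallback sets out from phosphonium salt 21 and dialdehyde 22 and comes back at iodide 25. The ylide 24 from 21 is condensed first with an excess of 22 to give the C35 aldehyde F6. The Takai olefination (CHI3, CrCl2) is then run on F6, which has only one aldehyde group, and gives 25.

Further compounds
F1 | step 16 | (5R)-5-[(2E)-4-{[tert-butyl(diphenyl)silyl]oxy}-3-methylbut-2-en-1-yl]-2,6,6-trimethylcyclohex-1-en-1-yl trifluoromethanesulfonate | FC(F)(F)S(=O)(=O)OC1=C(C)CC[C@H](C/C=C(\C)CO[Si](c2ccccc2)(c2ccccc2)C(C)(C)C)C1(C)C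
F2 | step 16 | triethyl{[(3S,4E,6E,8E,10E,12E,14E,16E,18E,20E,22E,24E)-2,6,10,14,19,23-hexamethyl-3-(3-methylbut-2-en-1-yl)-25-(trimethylstannyl)pentacosa-4,6,8,10,12,14,16,18,20,22,24-undecaen-2-yl]oxy}silane | CC(C)=CC[C@@H](/C=C/C(C)=C/C=C/C(C)=C/C=C/C(C)=C/C=C/C=C(C)/C=C/C=C(C)/C=C/[Sn](C)(C)C)C(C)(C)O[Si](CC)(CC)CC
F3 | step 2 | (3R)-3-(but-3-en-1-yl)-2,2-dimethylcyclohexan-1-one | O=C1CCC[C@H](CCC=C)C1(C)C
F4 | step 2 | (3S,6RS)-3-(but-3-en-1-yl)-2,2,6-trimethylcyclohexan-1-one | CC1CC[C@H](CCC=C)C(C)(C)C1=O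
F5 | step 2 | (3R,6RS)-3-[(2E)-but-2-en-1-yl]-2,2,6-trimethylcyclohexan-1-one | CC1CC[C@H](C/C=C/C)C(C)(C)C1=O
F6 | step 14 | (2E,4E,6E,8E,10E,12E,14E,16E,18E,20E,22S)-2,6,11,15,19,23-hexamethyl-22-(3-methylbut-2-en-1-yl)-23-[(triethylsilyl)oxy]tetracosa-2,4,6,8,10,12,14,16,18,20-decaenal | CC(C)=CC[C@@H](/C=C/C(C)=C/C=C/C(C)=C/C=C/C(C)=C/C=C/C=C(C)/C=C/C=C(C)/C=O)C(C)(C)O[Si](CC)(CC)CC
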